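The disconnection removes both rings A at once: in each half the bicyclo[3.1.0]hexane (cyclopropane C1–C2–C3 on cyclopentane C1–C3–C4–C5–C10) is cut at C1–C3 and C2–C3. Forward, one twofold rhodium-carbene cyclopropanation lets a diazoacetyl group on C5 (C4=O, C3=N2) add to the C1=C2 vinyl group on C10, closing two cyclopentanones and two cyclopropanes and setting C1, C3, C1′, C3′. It exploits the trans-diequatorial C5/C10 pair on ring B, which gives the trans A/B fusion, and the C9–C9′ cyclobutane bond, which blocks one vinyl face. The precursor is the head-to-head cyclobutane bis(butenolide) bis(diazoketone), made by [2+2] photodimerisation of a seco-monomer.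

Key step: step 8

Remark: lindenane numbering (C1–C15, primed in the second half) is used for all intermediates, and β is the face of ring B that carries the C14 methyl.

Step 1
Reactants: 1 tert-butyl acetoacetate; 2 methyl vinyl ketone
Product: 4 racemic tert-butyl 2-methyl-4-oxocyclohex-2-ene-1-carboxylate, via Michael adduct 3 (not isolated)
Conditions: t-BuOK (5 mol%), t-BuOH, 0 °C to rt; then pyrrolidine, AcOH (20 mol% each), PhH, reflux, Dean–Stark
Reagents that add atoms: none
Why: Michael addition of the β-keto ester to the enone, then enamine-mediated intramolecular aldol condensation of the terminal methyl ketone onto the acetyl carbonyl (Robinson annulation, as in the Hagemann ester synthesis), should give the conjugated cyclohexenone; C5 is formed racemic and is labile at this stage.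

Step 2
Reactants: 4 racemic tert-butyl 2-methyl-4-oxocyclohex-2-ene-1-carboxylate; 5 vinylmagnesium bromide
Product: 7 racemic tert-butyl (1R*,2S*)-2-ethenyl-2-methyl-4-oxocyclohexane-1-carboxylate, via silyl enol ether 6 (not isolated)
Conditions: CuBr·SMe2 (10 mol%), TMSCl, THF, −78 to −40 °C; then 1 M HCl, 0 °C
Reagents that add atoms: none
Why: Copper-catalysed conjugate addition of the Grignard reagent, accelerated by TMSCl, should create the quaternary C10; the C5 ester sits pseudoaxial to avoid A(1,2) strain with the C10 methyl, so the vinyl group should enter on the opposite face (vinyl trans to ester, methyl cis to ester).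

Step 3
Reactants: 7 racemic tert-butyl (1R*,2S*)-2-ethenyl-2-methyl-4-oxocyclohexane-1-carboxylate
Product: 8 tert-butyl (1R,2S)-2-ethenyl-2-methyl-4-oxocyclohexane-1-carboxylate
Conditions: preparative SFC, amylose tris(3,5-dimethylphenylcarbamate) stationary phase, CO2/MeOH, 35 °C
Reagents that add atoms: none
Why: Resolution by chromatography on a chiral stationary phase should separate the enantiomers of this configurationally stable keto ester (C10 quaternary, C5 not enolisable under neutral conditions); the (1R,2S) fraction would be identified by X-ray analysis of a heavy-atom hydrazone.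

Step 4
Reactants: 8 tert-butyl (1R,2S)-2-ethenyl-2-methyl-4-oxocyclohexane-1-carboxylate; 9 ethyl pyruvate
Product: 12 tert-butyl (1R,2S)-5-(1-ethoxy-2-hydroxy-1-oxopropan-2-yl)-2-ethenyl-2-methyl-4-oxocyclohexane-1-carboxylate (C7/C11 epimer mixture), via lithium enolate 10 (not isolated), via chlorozinc enolate 11 (not isolated)
Conditions: LiN(i-Pr)2 (1.1 equiv), THF, −78 °C; ZnCl2; 9, −78 °C; aq NH4Cl
Reagents that add atoms: none
Why: Kinetic deprotonation should occur at C7, the α-methylene remote from the quaternary C10 (the ester α-H at C5 is far less acidic), and the zinc enolate should add to the ketone carbonyl of the pyruvate (directed aldol addition); the new centres C7 and C11 are erased in step 5.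

Step 5
Reactants: 12 aldol adduct
Product: 14 (5R,6R)-6-ethenyl-3,6-dimethyl-2-oxo-2,4,5,6-tetrahydro-1-benzofuran-5-carboxylic acid (seco-monomer), via tert-butyl dienolide ester 13 (not isolated)
Conditions: TsOH·H2O (0.3 equiv), PhMe, reflux, Dean–Stark
Reagents that add atoms: none
Why: Acid-catalysed dehydration across C7–C11 and lactonisation of the ethyl ester onto the C8 enol toward C9 (butenolide annulation) should give the conjugated γ-alkylidene butenolide (C9=C8–O, C7=C11), and the same acid should cleave the tert-butyl ester by loss of isobutene; C5 and C10 are not touched.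

Step 6
Reactants: 14 seco-monomer acid (two molecules)
Product: 15 C2-symmetric head-to-head anti cyclobutane bis(butenolide) 5,5′-dicarboxylic acid (C8–C8′ and C9–C9′ bonds on the α faces; 10,10′-divinyl)
Conditions: hν (medium-pressure Hg lamp, Pyrex), degassed MeCN, 0.2 M, rt
Reagents that add atoms: second molecule of 14 ((5R,6R)-6-ethenyl-3,6-dimethyl-2-oxo-2,4,5,6-tetrahydro-1-benzofuran-5-carboxylic acid), C=C[C@]1(C)C=C2OC(=O)C(C)=C2C[C@H]1C(=O)O
Why: [2+2] photodimerisation of two molecules of the γ-alkylidene butenolide, a reaction known for lindenane dienolides, should join C9 to C9′ first (leaving two C8 radicals stabilised by oxygen and the butenolide) and then C8 to C8′; each monomer should react on its α face, anti to the axial C14 methyl, with the two ring B units anti across the cyclobutane, which sets C8, C9, C8′ and C9′.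

Step 7
Reactants: 15 dimer diacid; 16 trimethylsilyldiazomethane (two equivalents react, one per acid chloride)
Product: 18 5,5′-bis(diazoacetyl)-10,10′-divinyl cyclobutane bis(butenolide), via bis(acid chloride) 17 (not isolated)
Conditions: (COCl)2 (2.5 equiv), DMF (cat.), CH2Cl2, 0 °C to rt, evaporate; then 16 (2 M in hexanes, 4 equiv), THF/MeCN, 0 °C to rt
Reagents that add atoms: trimethylsilyldiazomethane (second equivalent of 16), C[Si](C)(C)C=[N+]=[N-]
Why: Acid chloride formation through the Vilsmeier reagent and C-acylation of one diazoalkane per acyl chloride with loss of the silyl group (first stage of the Arndt–Eistert sequence) should give the two α-diazoketones; no amine base is present, so the α-branched acid chlorides cannot form ketenes and C5/C5′ should keep their configuration.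

Step 8
Reactants: 18 bis(diazoketone)
Product: 19 4,4′-diketone of the dimer (bis(cyclopropyl ketone), both cyclopentanones and both cyclopropanes closed)
Conditions: Rh2(OAc)4 (5 mol%), CH2Cl2, rt, slow addition of 18 over 6 h
Reagents that add atoms: none
Why: Rh2(OAc)4 (divalent rhodium) should expel N2 from each diazoketone to give an electrophilic rhodium carbene at C3, which adds in a concerted, asynchronous [2+1] fashion to the C1=C2 vinyl group held gauche to it by the trans-diequatorial C5 and C10 substituents of chair ring B. The closest known reaction type is the intramolecular cyclopropanation of α-diazoketones bearing a γ,δ-alkene, which gives bicyclo[3.1.0]hexan-2-ones. Each cyclopentanone (C10–C1–C3–C4–C5) closes in the 5-exo sense, C2 staying outside that ring, and each cyclopropane (C1–C2–C3) closes by the carbene [2+1] addition itself. C1 and C3 are necessarily cis to each other (syn addition through a one-atom tether); their sense relative to C10 is set by the vinyl rotamer, and the rotamer with C2 on the β face beside the C14 methyl should react because the α rotamer would push C2 against the pseudo-axial C9–C9′ cyclobutane bond. The step needs chemoselectivity for the vinyl group over C–H insertion and over the butenolides, which the proximity of the vinyl group, the diverging equatorial C9–H bond and the electron-poor, tetrasubstituted C7=C11 alkenes should secure. Slow addition should suppress carbene dimerisation, and the C2 symmetry means both halves face the same choice.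

Step 9
Reactants: 19 4,4′-diketone
Product: 20 target CNP0265879.1
Conditions: Zn, CH2Br2, TiCl4 (reagent preformed in THF, 5 °C); then 19, CH2Cl2, 0 °C to rt; aq NaHCO3
Reagents that add atoms: dibromomethane (two equivalents, one per ketone), BrCBr.BrCBr
Why: Lombardo–Takai methylenation with the gem-dizinc/titanium reagent should convert both ketones into exocyclic methylenes; the reagent is non-basic, so the enolisable trans ring-fusion centres C5/C5′ should not epimerise, and it does not attack lactones.

Compound list
1 | tert-butyl acetoacetate (tert-butyl 3-oxobutanoate) | CC(=O)CC(=O)OC(C)(C)C | starting material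
2 | methyl vinyl ketone (but-3-en-2-one) | C=CC(C)=O | starting material
3 | tert-butyl 2-acetyl-5-oxohexanoate, racemic Michael adduct | CC(=O)CCC(C(C)=O)C(=O)OC(C)(C)C | intermediate
4 | tert-butyl 2-methyl-4-oxocyclohex-2-ene-1-carboxylate, racemic | CC1=CC(=O)CCC1C(=O)OC(C)(C)C | intermediate
5 | vinylmagnesium bromide | C=C[Mg]Br | starting material
6 | tert-butyl (1R*,2R*)-2-ethenyl-2-methyl-4-(trimethylsilyloxy)cyclohex-3-ene-1-carboxylate, racemate with vinyl trans to ester (both enantiomers written) | C=C[C@]1(C)C=C(O[Si](C)(C)C)CC[C@H]1C(=O)OC(C)(C)C.C=C[C@@]1(C)C=C(O[Si](C)(C)C)CC[C@@H]1C(=O)OC(C)(C)C | intermediate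
7 | tert-butyl (1R*,2S*)-2-ethenyl-2-methyl-4-oxocyclohexane-1-carboxylate, racemate with vinyl trans to ester (both enantiomers written) | C=C[C@]1(C)CC(=O)CC[C@H]1C(=O)OC(C)(C)C.C=C[C@@]1(C)CC(=O)CC[C@@H]1C(=O)OC(C)(C)C | intermediate
8 | tert-butyl (1R,2S)-2-ethenyl-2-methyl-4-oxocyclohexane-1-carboxylate | C=C[C@]1(C)CC(=O)CC[C@H]1C(=O)OC(C)(C)C | intermediate
9 | ethyl pyruvate | CCOC(=O)C(C)=O | starting material
10 | lithium enolate of 8 (C7=C8–OLi) | C=C[C@]1(C)CC(O[Li])=CC[C@H]1C(=O)OC(C)(C)C | intermediate
11 | chlorozinc enolate of 8 (C7=C8–OZnCl) | C=C[C@]1(C)CC(O[Zn]Cl)=CC[C@H]1C(=O)OC(C)(C)C | intermediate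
12 | tert-butyl (1R,2S)-5-(1-ethoxy-2-hydroxy-1-oxopropan-2-yl)-2-ethenyl-2-methyl-4-oxocyclohexane-1-carboxylate, epimer mixture at C7 and C11 | C=C[C@]1(C)CC(=O)C(C(C)(O)C(=O)OCC)C[C@H]1C(=O)OC(C)(C)C | intermediate
13 | tert-butyl (5R,6R)-6-ethenyl-3,6-dimethyl-2-oxo-2,4,5,6-tetrahydro-1-benzofuran-5-carboxylate | C=C[C@]1(C)C=C2OC(=O)C(C)=C2C[C@H]1C(=O)OC(C)(C)C | intermediate
14 | (5R,6R)-6-ethenyl-3,6-dimethyl-2-oxo-2,4,5,6-tetrahydro-1-benzofuran-5-carboxylic acid (seco-monomer: dienolide C9=C8–O and C7=C11, 10-vinyl, 5-CO2H) | C=C[C@]1(C)C=C2OC(=O)C(C)=C2C[C@H]1C(=O)O | intermediate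
15 | head-to-head anti cyclobutane dimer of 14: 8,8′:9,9′-linked bis(butenolide) 5,5′-dicarboxylic acid, 10,10′-divinyl, H9/H9′ and O8/O8′ β, C2-symmetric | C=C[C@@]2(C)[C@H](C(=O)O)CC1=C(C)C(=O)O[C@]13[C@H]2[C@H]1[C@@](C)(C=C)[C@H](C(=O)O)CC2=C(C)C(=O)O[C@@]213 | intermediate
16 | trimethylsilyldiazomethane | C[Si](C)(C)C=[N+]=[N-] | starting material
17 | 5,5′-bis(chlorocarbonyl) derivative of 15 | C=C[C@@]2(C)[C@H](C(=O)Cl)CC1=C(C)C(=O)O[C@]13[C@H]2[C@H]1[C@@](C)(C=C)[C@H](C(=O)Cl)CC2=C(C)C(=O)O[C@@]213 | intermediate
18 | 5,5′-bis(diazoacetyl)-10,10′-divinyl cyclobutane bis(butenolide) (key-step precursor) | C=C[C@@]2(C)[C@H](C(=O)C=[N+]=[N-])CC1=C(C)C(=O)O[C@]13[C@H]2[C@H]1[C@@](C)(C=C)[C@H](C(=O)C=[N+]=[N-])CC2=C(C)C(=O)O[C@@]213 | intermediate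
19 | 4,4′-diketone of the dimer (bis-nor-methylene target; cyclopropane C2 and C14 methyl both β, H5 α) | O=C1[C@H]2C[C@H]2[C@@]2(C)[C@H]1CC1=C(C)C(=O)O[C@]13[C@H]2[C@H]1[C@@]2(C)[C@@H]4C[C@@H]4C(=O)[C@@H]2CC2=C(C)C(=O)O[C@@]213 | intermediate
20 | CNP0265879.1 | C=C1[C@H]2C[C@H]2[C@@]2(C)[C@H]1CC1=C(C)C(=O)O[C@]13[C@H]2[C@H]1[C@@]2(C)[C@@H]4C[C@@H]4C(=C)[C@@H]2CC2=C(C)C(=O)O[C@@]213 | target

Total step count: 9. Longest linear sequence: 9 steps (1 to 20).

Steps most likely to fail

Step 8. The carbene may add to the wrong vinyl face in one or both halves, or C–H insertion may compete on the congested dimer. In the fallback C2 would be delivered by a hydroxyl-directed zinc carbenoid instead of a tethered carbene. It sets out from 15, through the acid chloride 17 made as in step 7. Stille acylation with tributyl(vinyl)stannane [PdCl2(PPh3)2, PhMe, 60 °C] would give the bis(vinyl ketone) F1. Ring-closing metathesis with the second-generation Grubbs catalyst (CH2Cl2, 40 °C) would close the trans-fused bis(cyclopentenone) F2. Luche reduction (NaBH4, CeCl3·7H2O, MeOH, −40 °C) from the α face, away from the C14 methyl, would give the 4β,4′β-diol F3. Simmons–Smith cyclopropanation (Et2Zn, CH2I2, CH2Cl2, 0 °C) syn to the hydroxyl groups would give the bis(cyclopropyl carbinol) F4 with C2 on the β face. Dess–Martin oxidation then comes back to the route at 19.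

Step 6. The seco-monomer may dimerise with poor head-to-head or facial selectivity, or its 1,4-diene (C8=C9 and C1=C2 on C10) may rearrange by a di-π-methane path.

Step 9. The ring-fusion centre C5 may epimerise, the Lewis acid may open the cyclopropyl ketone, or the reaction may stall after one ketone. In the fallback the methylene would be built in two stages by a Peterson olefination. It sets out from 19. Me3SiCH2Li with CeCl3 (THF, −78 °C) should add to the two ketones only and give the bis(β-hydroxysilane) F5, in which C5 is no longer α to a carbonyl. KH (THF, 0 °C) would then eliminate the silanolate and come back to the route at 20.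

Further compounds
F1 | step 8 | 5,5′-bis(propenoyl)-10,10′-divinyl cyclobutane bis(butenolide) | C=C[C@@]2(C)[C@H](C(=O)C=C)CC1=C(C)C(=O)O[C@]13[C@H]2[C@H]1[C@@](C)(C=C)[C@H](C(=O)C=C)CC2=C(C)C(=O)O[C@@]213
F2 | step 8 | bis(cyclopentenone) of the dimer (C1=C3, C4=O in each half) | O=C1C=C[C@@]2(C)[C@H]1CC1=C(C)C(=O)O[C@]13[C@H]2[C@H]1[C@@]2(C)C=CC(=O)[C@@H]2CC2=C(C)C(=O)O[C@@]213
F3 | step 8 | 4β,4′β-diol, bis(cyclopentenol) of the dimer | O[C@H]1C=C[C@@]2(C)[C@H]1CC1=C(C)C(=O)O[C@]13[C@H]2[C@H]1[C@@]2(C)C=C[C@H](O)[C@@H]2CC2=C(C)C(=O)O[C@@]213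
F4 | step 8 | 4β,4′β-diol with both cyclopropanes closed (bis(cyclopropyl carbinol)) | O[C@H]1[C@H]2C[C@H]2[C@@]2(C)[C@H]1CC1=C(C)C(=O)O[C@]13[C@H]2[C@H]1[C@@]2(C)[C@@H]4C[C@@H]4[C@H](O)[C@@H]2CC2=C(C)C(=O)O[C@@]213
F5 | step 9 | 4,4′-bis(hydroxy)-4,4′-bis(trimethylsilylmethyl) adduct of 19 | C[Si](C)(C)CC1(O)[C@H]2C[C@H]2[C@@]2(C)[C@H]1CC1=C(C)C(=O)O[C@]13[C@H]2[C@H]1[C@@]2(C)[C@@H]4C[C@@H]4C(O)(C[Si](C)(C)C)[C@@H]2CC2=C(C)C(=O)O[C@@]213
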